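**Plan**

- Numbering (germacranolide): ring carbons C1–C10; lactone O–C6 and C12(=O); exo-methylene C11=C13; formyl C14 on C10; acetoxymethyl C15 on C4; acyloxy group on C8.
- Cuts, in order: the C8 ester; then C7–C8, the bond from the β-carbon of the α-methylene-γ-butyrolactone (ring O–C6–C7–C11–C12) to the carbinol C8. The unit C13=C11–C7–C8–OH is the retron of an allylmetal addition, so this cut opens the ten-membered ring to a 3-(bromomethyl)butenolide aldehyde. Then C1=C10 (Wittig), C11–C12 and O–C12 (CO insertion), C6–C7 (alkynylation), C4=C5 (Wittig).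
- Forward: chain C3–C6 with C15; C6 carbinol with the C7/C11/C13 alkyne; butenolide (first ring); C1=C10 with C8, C9 and C14; ten-membered ring (last ring); acylation of C8.
- Stereochemistry: C6 from a catalytic asymmetric alkynylation. C7 and C8 from C6 during ring closure (attack anti to the C6 substituent; chair transition state of an allylmetal locked E by the butenolide ring). Both ring-cis trisubstituted olefins from E-selective Wittig reactions of α-substituted stabilised ylides. The acyl centre from (S)-2-methylbutanoic anhydride.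
- The C15 acetate and the C14 aldehyde are in place before ring closure, so only the acylation follows it.

Key step: step 17

Remark: the (S,S) enantiomer of ProPhenol is assumed to give the 4R alcohol in step 4; if the sense of induction is the opposite, the (R,R) ligand is used and nothing else changes. TBS = tert-butyldimethylsilyl.

**Route**

Step 1
Reactants: 1 (ethoxycarbonylmethylene)triphenylphosphorane; 2 allyl bromide
Product: 4 ethyl 2-(triphenylphosphoranylidene)pent-4-enoate, via allylated phosphonium bromide 3 (not isolated)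
Conditions: CHCl3, reflux; then aq. NaOH, CH2Cl2, rt
Reagents that add atoms: none
Why: C-alkylation of the stabilised ylide by the reactive allylic bromide and deprotonation of salt 3 should give the α-allyl ylide (ylide alkylation), which carries C15, C4, C3, C2 and C1; no stereocentre is formed.

Step 2
Reactants: 4 ethyl 2-(triphenylphosphoranylidene)pent-4-enoate; 5 2,2-dimethoxyacetaldehyde
Product: 6 ethyl (2E)-4,4-dimethoxy-2-(prop-2-en-1-yl)but-2-enoate
Conditions: CH2Cl2, rt (5 as its 60% aqueous solution)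
Reagents that add atoms: none
Why: The Wittig reaction of an α-substituted ester-stabilised ylide with an unhindered α-alkoxy aldehyde is E-selective, which places C6 trans to the ester carbon C15 and cis to C3, the ring-cis C4=C5 geometry of the target.

Step 3
Reactants: 6 ethyl (2E)-4,4-dimethoxy-2-(prop-2-en-1-yl)but-2-enoate
Product: 7 ethyl (2E)-4-oxo-2-(prop-2-en-1-yl)but-2-enoate
Conditions: Amberlyst-15, acetone/H2O, rt
Reagents that add atoms: water, O
Why: Acid-catalysed acetal hydrolysis should free the C6 aldehyde while the ester survives, and because the aldehyde is trans to the ester no cyclic pseudo-ester can form.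

Step 4
Reactants: 7 ethyl (2E)-4-oxo-2-(prop-2-en-1-yl)but-2-enoate; 8 tert-butyldimethyl(prop-2-yn-1-yloxy)silane
Product: 10 ethyl (2E,4R)-4-hydroxy-2-(prop-2-en-1-yl)-7-(TBS-oxy)hept-2-en-5-ynoate, via alkynyl(methyl)zinc 9 (not isolated)
Conditions: Me2Zn (3 equiv), (S,S)-ProPhenol (10 mol %), Ph3P=O (20 mol %), toluene, 0 °C
Reagents that add atoms: none
Why: Zinc–ProPhenol asymmetric alkynylation of an α,β-unsaturated aldehyde should deliver the alkynylzinc 9 in a 1,2 sense to one face of the aldehyde inside the dinuclear zinc catalyst, which sets C6 (4R here) under reagent control and brings in C7, C11 and C13.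

Step 5
Reactants: 10 ethyl (2E,4R)-4-hydroxy-2-(prop-2-en-1-yl)-7-(TBS-oxy)hept-2-en-5-ynoate
Product: 11 (2E,4R)-2-(prop-2-en-1-yl)-7-(TBS-oxy)hept-2-en-5-yne-1,4-diol
Conditions: i-Bu2AlH (3.5 equiv), CH2Cl2, −78 °C; aq. potassium sodium tartrate
Reagents that add atoms: none
Why: i-Bu2AlH reduction of the conjugated ester is 1,2-selective at low temperature and gives the C15 allylic alcohol, which removes the enoate before the alkoxide-directed hydride reagent of the next step could reduce it in a conjugate sense.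

Step 6
Reactants: 11 (2E,4R)-2-(prop-2-en-1-yl)-7-(TBS-oxy)hept-2-en-5-yne-1,4-diol
Product: 13 (2E,4R,5Z)-6-iodo-2-(prop-2-en-1-yl)-7-(TBS-oxy)hepta-2,5-diene-1,4-diol, via cyclic alkenylalanate 12 (not isolated)
Conditions: NaAlH2(OCH2CH2OMe)2 (3 equiv), THF, 0 °C → rt; then I2, −78 °C
Reagents that add atoms: iodine, [I][I]
Why: Alkoxide-directed trans-hydroalumination of the propargylic alcohol puts hydride on C7 and aluminium on C11 in the five-membered alanate 12 (the silyl ether on C13 cannot direct), and iodinolysis with retention should give the vinyl iodide with iodine cis to C6.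

Step 7
Reactants: 13 (2E,4R,5Z)-6-iodo-2-(prop-2-en-1-yl)-7-(TBS-oxy)hepta-2,5-diene-1,4-diol
Product: 14 (5R)-5-[(1E)-2-(hydroxymethyl)penta-1,4-dien-1-yl]-3-[(TBS-oxy)methyl]furan-2(5H)-one
Conditions: PdCl2(PPh3)2 (5 mol %), CO (1 atm), K2CO3, THF, rt
Reagents that add atoms: carbon monoxide, [C-]#[O+]
Why: Palladium-catalysed carbonylative lactonisation (oxidative addition of the vinyl iodide, CO insertion, capture of the acylpalladium by the cis C6 hydroxyl) should close the butenolide with C12, while the C15 hydroxyl is trans to C6 and cannot reach; C6 is not touched.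

Step 8
Reactants: 14 (5R)-5-[(1E)-2-(hydroxymethyl)penta-1,4-dien-1-yl]-3-[(TBS-oxy)methyl]furan-2(5H)-one
Product: 15 (5R)-5-[(1E)-2-(acetoxymethyl)penta-1,4-dien-1-yl]-3-[(TBS-oxy)methyl]furan-2(5H)-one
Conditions: Ac2O, pyridine, CH2Cl2, 0 °C
Reagents that add atoms: acetic anhydride, CC(=O)OC(C)=O
Why: Acetylation of the only free hydroxyl installs the C15 acetate of the target after the last hydride step, and pyridine alone is too weak a base to enolise the γ-position (C6) of the butenolide.

Step 9
Reactants: 15 (5R)-5-[(1E)-2-(acetoxymethyl)penta-1,4-dien-1-yl]-3-[(TBS-oxy)methyl]furan-2(5H)-one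
Product: 17 (5R)-5-[(1E)-2-(acetoxymethyl)-5-hydroxypent-1-en-1-yl]-3-[(TBS-oxy)methyl]furan-2(5H)-one, via B-alkyl-9-BBN adduct 16 (not isolated)
Conditions: 9-BBN, THF, 0 °C → rt; then 30% H2O2, aq. NaOAc, 0 °C
Reagents that add atoms: hydrogen peroxide, OO
Why: Anti-Markovnikov hydroboration with 9-BBN is selective for the monosubstituted terminal alkene over the trisubstituted and the conjugated olefin, and acetate-buffered oxidation of 16 should give the C1 alcohol without cleaving the acetate or epimerising C6.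

Step 10
Reactants: 17 (5R)-5-[(1E)-2-(acetoxymethyl)-5-hydroxypent-1-en-1-yl]-3-[(TBS-oxy)methyl]furan-2(5H)-one
Product: 18 (5R)-5-[(1E)-2-(acetoxymethyl)-5-oxopent-1-en-1-yl]-3-[(TBS-oxy)methyl]furan-2(5H)-one
Conditions: Dess–Martin periodinane, NaHCO3, CH2Cl2, 0 °C → rt
Reagents that add atoms: none
Why: Buffered Dess–Martin oxidation gives the C1 aldehyde under non-basic conditions that should leave C6 and the butenolide olefin in place.

Step 11
Reactants: 19 (3-bromopropoxy)(tert-butyl)dimethylsilane; 20 triphenylphosphine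
Product: 21 [3-(TBS-oxy)propyl]triphenylphosphonium bromide
Conditions: MeCN, reflux
Reagents that add atoms: none
Why: SN2 quaternisation of triphenylphosphine by the primary bromide gives the salt that carries C8, C9 and C10.

Step 12
Reactants: 21 [3-(TBS-oxy)propyl]triphenylphosphonium bromide; 22 ethyl formate
Product: 24 4-(TBS-oxy)-2-(triphenylphosphoranylidene)butanal, via non-stabilised ylide 23 (not isolated)
Conditions: n-BuLi (1 equiv), THF, −78 → 0 °C; then 22, −78 °C → rt
Reagents that add atoms: none
Why: C-formylation of the non-stabilised ylide 23 by the formate (ylide acylation) gives an acylphosphonium ethoxide that collapses to the formyl-stabilised ylide, which brings in C14 at the aldehyde level.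

Step 13
Reactants: 18 (5R)-5-[(1E)-2-(acetoxymethyl)-5-oxopent-1-en-1-yl]-3-[(TBS-oxy)methyl]furan-2(5H)-one; 24 4-(TBS-oxy)-2-(triphenylphosphoranylidene)butanal
Product: 25 (5R)-5-[(1E,5E)-2-(acetoxymethyl)-6-formyl-8-(TBS-oxy)octa-1,5-dien-1-yl]-3-[(TBS-oxy)methyl]furan-2(5H)-one
Conditions: toluene, 80 °C
Reagents that add atoms: none
Why: The Wittig reaction of an α-substituted formyl-stabilised ylide with an aliphatic aldehyde is E-selective and near neutral, so C14 should end trans to C2 and C9 cis to C2 (ring-cis C1=C10) with no later hydride step needed for the enal.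

Step 14
Reactants: 25 (5R)-5-[(1E,5E)-2-(acetoxymethyl)-6-formyl-8-(TBS-oxy)octa-1,5-dien-1-yl]-3-[(TBS-oxy)methyl]furan-2(5H)-one
Product: 26 (5R)-5-[(1E,5E)-2-(acetoxymethyl)-6-formyl-8-hydroxyocta-1,5-dien-1-yl]-3-(hydroxymethyl)furan-2(5H)-one
Conditions: HF·pyridine, pyridine, THF, 0 °C → rt
Reagents that add atoms: none
Why: Fluoride cleavage of the two primary silyl ethers under buffered acidic conditions should spare the acetate, the enal and the base-sensitive butenolide.

Step 15
Reactants: 26 (5R)-5-[(1E,5E)-2-(acetoxymethyl)-6-formyl-8-hydroxyocta-1,5-dien-1-yl]-3-(hydroxymethyl)furan-2(5H)-one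
Product: 27 (5R)-5-[(1E,5E)-2-(acetoxymethyl)-6-formyl-8-hydroxyocta-1,5-dien-1-yl]-3-(bromomethyl)furan-2(5H)-one
Conditions: NBS, Me2S, CH2Cl2, −20 → 0 °C
Reagents that add atoms: N-bromosuccinimide, O=C1CCC(=O)N1Br
Why: Corey–Kim bromination converts allylic alcohols selectively, so only the C13 hydroxyl should become the bromide while the saturated C8 alkoxysulfonium salt reverts to the alcohol on work-up, and SN2 or SN2′ delivery of bromide would both lead to the conjugated primary bromide.

Step 16
Reactants: 27 (5R)-5-[(1E,5E)-2-(acetoxymethyl)-6-formyl-8-hydroxyocta-1,5-dien-1-yl]-3-(bromomethyl)furan-2(5H)-one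
Product: 28 (5R)-5-[(1E,5E)-2-(acetoxymethyl)-6-formyl-8-oxoocta-1,5-dien-1-yl]-3-(bromomethyl)furan-2(5H)-one
Conditions: Dess–Martin periodinane, NaHCO3, CH2Cl2, 0 °C; used crude at once
Reagents that add atoms: none
Why: Buffered Dess–Martin oxidation of the remaining primary alcohol gives the β,γ-unsaturated C8 aldehyde without base, and immediate use should prevent migration of the C1=C10 double bond into conjugation with it.

Step 17
Reactants: 28 (5R)-5-[(1E,5E)-2-(acetoxymethyl)-6-formyl-8-oxoocta-1,5-dien-1-yl]-3-(bromomethyl)furan-2(5H)-one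
Product: 30 [(3aR,4S,6E,10E,11aR)-6-formyl-4-hydroxy-3-methylidene-2-oxo-2,3,3a,4,5,8,9,11a-octahydrocyclodeca[b]furan-10-yl]methyl acetate, via allylchromium dichloride 29 (not isolated)
Conditions: CrCl2 (8 equiv), THF, rt, syringe-pump addition of 28 to a final 2 mM; aq. NH4Cl
Reagents that add atoms: none
Why: Proposed new method: two equivalents of CrCl2 reduce the allylic bromide to the allylchromium 29 (chromium on C13), which adds through its γ-carbon C7 to the C8 aldehyde in a six-membered chair (Zimmerman–Traxler) transition state with transposition of the double bond to C11=C13, so that one event closes the ring and creates the exo-methylene, C7 and C8; the closest known reactions are the intermolecular chromium-, zinc- or indium-mediated additions of 3-(bromomethyl)furan-2(5H)-ones to aldehydes and the intramolecular Nozaki–Hiyama allylations of aldehydes by 2-(bromomethyl)acrylates that close ten-membered carbocycles, and only their combination is new. The ten-membered carbocycle is closed by C7–C8 bond formation, 10-exo-trig at the aldehyde and SE2′ at the allyl unit. C7 is controlled by C6: the chain leaves C6 on one face of the flat butenolide and the aldehyde should reach C7 from the other, the usual anti approach to a 5-substituted butenolide, reinforced here because a trans junction (anticlinal C5–C6–C7–C8) fits a cis,cis-cyclodeca-1,5-diene better than an eclipsed cis one. C8 is controlled by the butenolide ring, which locks the allylmetal as the E-type γ-substituted isomer (C6 trans to C13), so that the chair with C9 equatorial gives the anti C7/C8 relation, that is 8S. The step needs ring closure to beat oligomerisation, secured by slow addition at high dilution and by the two ring-cis trisubstituted olefins that fold C8 back towards C7, and it needs the C8 aldehyde to react in preference to the C14 enal, secured because the enal is less electrophilic and cannot be reached by C7 without forming an E-cyclononene.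

Step 18
Reactants: 30 [(3aR,4S,6E,10E,11aR)-6-formyl-4-hydroxy-3-methylidene-2-oxo-2,3,3a,4,5,8,9,11a-octahydrocyclodeca[b]furan-10-yl]methyl acetate; 31 (2S)-2-methylbutanoic anhydride
Product: 32 (3aR,4S,6E,10E,11aR)-10-(acetoxymethyl)-6-formyl-3-methylidene-2-oxo-2,3,3a,4,5,8,9,11a-octahydrocyclodeca[b]furan-4-yl (2S)-2-methylbutanoate (CNP0230988.8)
Conditions: DMAP (10 mol %), pyridine, CH2Cl2, 0 °C → rt
Reagents that add atoms: none
Why: DMAP-catalysed acylation of the secondary C8 alcohol by the enantiopure anhydride installs the ester with retention at C8 and without epimerising the acyl α-centre.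

**Compound list**

1 | (ethoxycarbonylmethylene)triphenylphosphorane | CCOC(=O)C=P(c1ccccc1)(c1ccccc1)c1ccccc1 | starting material
2 | allyl bromide | C=CCBr | starting material
3 | [1-(ethoxycarbonyl)but-3-en-1-yl]triphenylphosphonium bromide (not isolated) | CCOC(=O)C(CC=C)[P+](c1ccccc1)(c1ccccc1)c1ccccc1.[Br-] | intermediate
4 | ethyl 2-(triphenylphosphoranylidene)pent-4-enoate | CCOC(=O)C(CC=C)=P(c1ccccc1)(c1ccccc1)c1ccccc1 | intermediate
5 | 2,2-dimethoxyacetaldehyde | COC(OC)C=O | starting material
6 | ethyl (2E)-4,4-dimethoxy-2-(prop-2-en-1-yl)but-2-enoate | CCOC(=O)/C(CC=C)=C/C(OC)OC | intermediate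
7 | ethyl (2E)-4-oxo-2-(prop-2-en-1-yl)but-2-enoate | CCOC(=O)/C(CC=C)=C/C=O | intermediate
8 | tert-butyldimethyl(prop-2-yn-1-yloxy)silane | C#CCO[Si](C)(C)C(C)(C)C | starting material
9 | methyl[3-(TBS-oxy)prop-1-yn-1-yl]zinc (not isolated) | C[Zn]C#CCO[Si](C)(C)C(C)(C)C | intermediate
10 | ethyl (2E,4R)-4-hydroxy-2-(prop-2-en-1-yl)-7-(TBS-oxy)hept-2-en-5-ynoate | CCOC(=O)/C(CC=C)=C/[C@@H](O)C#CCO[Si](C)(C)C(C)(C)C | intermediate
11 | (2E,4R)-2-(prop-2-en-1-yl)-7-(TBS-oxy)hept-2-en-5-yne-1,4-diol | OC/C(CC=C)=C/[C@@H](O)C#CCO[Si](C)(C)C(C)(C)C | intermediate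
12 | disodium salt of the cyclic alkenylalanate of 11: aluminium bridges O4 and C6 in a five-membered ring and carries two 2-methoxyethoxy groups; O1 is bound to a hydridobis(2-methoxyethoxy)aluminate (not isolated) | [Na+].[Na+].COCCO[Al-]1(OCCOC)O[C@H](/C=C(\CC=C)CO[Al-]([H])(OCCOC)OCCOC)C=C1CO[Si](C)(C)C(C)(C)C | intermediate
13 | (2E,4R,5Z)-6-iodo-2-(prop-2-en-1-yl)-7-(TBS-oxy)hepta-2,5-diene-1,4-diol | OC/C(CC=C)=C/[C@@H](O)/C=C(\I)CO[Si](C)(C)C(C)(C)C | intermediate
14 | (5R)-5-[(1E)-2-(hydroxymethyl)penta-1,4-dien-1-yl]-3-[(TBS-oxy)methyl]furan-2(5H)-one | OC/C(CC=C)=C/[C@H]1OC(=O)C(CO[Si](C)(C)C(C)(C)C)=C1 | intermediate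
15 | (5R)-5-[(1E)-2-(acetoxymethyl)penta-1,4-dien-1-yl]-3-[(TBS-oxy)methyl]furan-2(5H)-one | CC(=O)OC/C(CC=C)=C/[C@H]1OC(=O)C(CO[Si](C)(C)C(C)(C)C)=C1 | intermediate
16 | 9-borabicyclo[3.3.1]nonane adduct of 15, boron on the terminal carbon C1 (not isolated) | CC(=O)OC/C(CCCB1C2CCCC1CCC2)=C/[C@H]1OC(=O)C(CO[Si](C)(C)C(C)(C)C)=C1 | intermediate
17 | (5R)-5-[(1E)-2-(acetoxymethyl)-5-hydroxypent-1-en-1-yl]-3-[(TBS-oxy)methyl]furan-2(5H)-one | CC(=O)OC/C(CCCO)=C/[C@H]1OC(=O)C(CO[Si](C)(C)C(C)(C)C)=C1 | intermediate
18 | (5R)-5-[(1E)-2-(acetoxymethyl)-5-oxopent-1-en-1-yl]-3-[(TBS-oxy)methyl]furan-2(5H)-one | CC(=O)OC/C(CCC=O)=C/[C@H]1OC(=O)C(CO[Si](C)(C)C(C)(C)C)=C1 | intermediate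
19 | (3-bromopropoxy)(tert-butyl)dimethylsilane | BrCCCO[Si](C)(C)C(C)(C)C | starting material
20 | triphenylphosphine | c1ccc(cc1)P(c1ccccc1)c1ccccc1 | starting material
21 | [3-(TBS-oxy)propyl]triphenylphosphonium bromide | CC(C)(C)[Si](C)(C)OCCC[P+](c1ccccc1)(c1ccccc1)c1ccccc1.[Br-] | intermediate
22 | ethyl formate | CCOC=O | starting material
23 | [3-(TBS-oxy)propylidene]triphenylphosphorane (not isolated) | CC(C)(C)[Si](C)(C)OCCC=P(c1ccccc1)(c1ccccc1)c1ccccc1 | intermediate
24 | 4-(TBS-oxy)-2-(triphenylphosphoranylidene)butanal | O=CC(CCO[Si](C)(C)C(C)(C)C)=P(c1ccccc1)(c1ccccc1)c1ccccc1 | intermediate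
25 | (5R)-5-[(1E,5E)-2-(acetoxymethyl)-6-formyl-8-(TBS-oxy)octa-1,5-dien-1-yl]-3-[(TBS-oxy)methyl]furan-2(5H)-one | CC(=O)OC/C(CC/C=C(/C=O)CCO[Si](C)(C)C(C)(C)C)=C/[C@H]1OC(=O)C(CO[Si](C)(C)C(C)(C)C)=C1 | intermediate
26 | (5R)-5-[(1E,5E)-2-(acetoxymethyl)-6-formyl-8-hydroxyocta-1,5-dien-1-yl]-3-(hydroxymethyl)furan-2(5H)-one | CC(=O)OC/C(CC/C=C(/C=O)CCO)=C/[C@H]1OC(=O)C(CO)=C1 | intermediate
27 | (5R)-5-[(1E,5E)-2-(acetoxymethyl)-6-formyl-8-hydroxyocta-1,5-dien-1-yl]-3-(bromomethyl)furan-2(5H)-one | CC(=O)OC/C(CC/C=C(/C=O)CCO)=C/[C@H]1OC(=O)C(CBr)=C1 | intermediate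
28 | (5R)-5-[(1E,5E)-2-(acetoxymethyl)-6-formyl-8-oxoocta-1,5-dien-1-yl]-3-(bromomethyl)furan-2(5H)-one | CC(=O)OC/C(CC/C=C(/C=O)CC=O)=C/[C@H]1OC(=O)C(CBr)=C1 | intermediate
29 | allylchromium dichloride of 28, chromium on C13 in place of bromine (not isolated) | CC(=O)OC/C(CC/C=C(/C=O)CC=O)=C/[C@H]1OC(=O)C(C[Cr](Cl)Cl)=C1 | intermediate
30 | [(3aR,4S,6E,10E,11aR)-6-formyl-4-hydroxy-3-methylidene-2-oxo-2,3,3a,4,5,8,9,11a-octahydrocyclodeca[b]furan-10-yl]methyl acetate | C=C1C(=O)O[C@@H]2/C=C(/COC(C)=O)CC/C=C(/C=O)C[C@H](O)[C@@H]12 | intermediate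
31 | (2S)-2-methylbutanoic anhydride | CC[C@H](C)C(=O)OC(=O)[C@@H](C)CC | starting material
32 | (3aR,4S,6E,10E,11aR)-10-(acetoxymethyl)-6-formyl-3-methylidene-2-oxo-2,3,3a,4,5,8,9,11a-octahydrocyclodeca[b]furan-4-yl (2S)-2-methylbutanoate | C=C1C(=O)O[C@@H]2/C=C(/COC(C)=O)CC/C=C(/C=O)C[C@H](OC(=O)[C@@H](C)CC)[C@@H]12 | target

**Step count and risks**

Total step count: 18. Longest linear sequence: 16 steps (steps 1–10 and 13–18); steps 11–12 make the ylide 24 on a side branch.

Steps most likely to fail:

1. Step 17 (Proposed new method). Bimolecular allylation may outrun the ten-membered closure and give oligomers. The aldehyde may reach C7 from the face of C5, or react through the chair with C9 axial, which would give the wrong relative configuration at C7 or C8. The allylchromium may also be captured by the C14 enal of a second molecule.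

2. Step 4. Enantiofacial discrimination may be poor with this doubly activated enal, or the alkynylzinc may add in a conjugate sense. The fallback sets out from 7 and comes back at 10. The lithium acetylide of 8 (n-BuLi, THF, −78 °C) adds to the aldehyde of 7 to give racemic ethyl (2E)-4-hydroxy-2-(prop-2-en-1-yl)-7-(TBS-oxy)hept-2-en-5-ynoate F1. Dess–Martin oxidation gives the ynone ethyl (2E)-4-oxo-2-(prop-2-en-1-yl)-7-(TBS-oxy)hept-2-en-5-ynoate F2. Reduction of F2 with catecholborane and the (R)-methyl-CBS oxazaborolidine, with the alkenyl group as the large and the alkynyl group as the small substituent, should return 10; the stereocentre is then set by reduction and not by addition.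

3. Step 13. The olefination with the weakly nucleophilic formyl ylide may be slow at 80 °C. That would give time for base- or heat-induced migration of the butenolide double bond towards C6 (loss of the stereocentre) or for aldol self-condensation of 18. The fallback sets out from 18 and comes back at 25. Non-basic methylenation of 18 with Zn, CH2Br2 and TiCl4 (Takai–Lombardo) gives the terminal alkene (5R)-5-[(1E)-2-(acetoxymethyl)hexa-1,5-dien-1-yl]-3-[(TBS-oxy)methyl]furan-2(5H)-one F3. The partner 4-(TBS-oxy)-2-methylidenebutanal F4 is made from commercial 4-(TBS-oxy)butanal with aqueous formaldehyde and pyrrolidinium propionate (Mannich methylenation). Cross-metathesis of F3 with F4 using the second-generation Hoveyda–Grubbs catalyst in CH2Cl2 at 40 °C should give 25, E-selective as with methacrolein, at a temperature and pH at which the butenolide is safe.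

Further compounds
F1 | step 4 | racemic ethyl (2E)-4-hydroxy-2-(prop-2-en-1-yl)-7-(TBS-oxy)hept-2-en-5-ynoate | CCOC(=O)/C(CC=C)=C/C(O)C#CCO[Si](C)(C)C(C)(C)C
F2 | step 4 | ethyl (2E)-4-oxo-2-(prop-2-en-1-yl)-7-(TBS-oxy)hept-2-en-5-ynoate | CCOC(=O)/C(CC=C)=C/C(=O)C#CCO[Si](C)(C)C(C)(C)C
F3 | step 13 | (5R)-5-[(1E)-2-(acetoxymethyl)hexa-1,5-dien-1-yl]-3-[(TBS-oxy)methyl]furan-2(5H)-one | CC(=O)OC/C(CCC=C)=C/[C@H]1OC(=O)C(CO[Si](C)(C)C(C)(C)C)=C1
F4 | step 13 | 4-(TBS-oxy)-2-methylidenebutanal | C=C(CCO[Si](C)(C)C(C)(C)C)C=O
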